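**Retrosynthetic overview**
1. The target is epioritin-(4β→6)-epioritin-4β-ol; the last step is global hydrogenolysis of its hexa-O-benzyl ether.
2. Key disconnection: the interflavan C4–C6 bond, made with C4 of the upper unit as a nucleophile (a flavan-4-yl anion equivalent from reductive opening of a 2,3-cis-3,4-epoxyflavan, the reverse of the usual C4 cation) and C6 of the lower unit as an electrophile (aryl bromide). A nickel/titanium cross-electrophile coupling sets C4 anti to the 3-oxygen.
3. One epoxide serves both halves: with water it gives the lower unit (2,3-cis-3,4-trans diol), which is then brominated at C6.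
4. The epoxide comes from a (2S)-flav-3-ene through a trans-bromohydrin, which places the oxygen cis to the 2-aryl group; the flavene comes from a (2S)-flavanone by reduction and dehydration.
5. Ring order: ring A is bought (gallacetophenone), ring C is closed as a chromone, ring B is attached by asymmetric conjugate addition (sets C2, from which all other stereocentres are relayed), then the oxirane, then the interflavan bond.

Assumption: flavan numbering is used for all chromane intermediates, and (R)-t-BuPyOx [(R)-4-tert-butyl-2-(pyridin-2-yl)-4,5-dihydrooxazole] is taken to give the (2S)-flavanone (inferred by analogy with cyclic enones); if the sense proves opposite, the other ligand enantiomer is used.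

**Route**

Step 1
Reactants: 1 2,3,4-trihydroxyacetophenone
Product: 2 1-[3,4-bis(benzyloxy)-2-hydroxyphenyl]ethan-1-one
Conditions: BnBr (2.1 equiv), K2CO3 (2.2 equiv), DMF, 25 °C
Reagents that add atoms: benzyl bromide, BrCc1ccccc1
Why: Williamson ether synthesis in which the 2-OH, held in a hydrogen bond to the acetyl carbonyl, is the least reactive phenol, so only the 3- and 4-OH are benzylated; no stereocentre is formed.

Step 2
Reactants: 2 1-[3,4-bis(benzyloxy)-2-hydroxyphenyl]ethan-1-one
Product: 4 7,8-bis(benzyloxy)-4H-chromen-4-one, via enaminone 3 (not isolated)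
Conditions: Me2NCH(OMe)2 (3 equiv), PhMe, 100 °C; then 2 M HCl, CH2Cl2, 40 °C
Reagents that add atoms: N,N-dimethylformamide dimethyl acetal, COC(OC)N(C)C
Why: Enaminone chromone synthesis, in which condensation of the methyl ketone with the amide acetal is followed by acid-promoted oxa-Michael addition of the phenol and loss of dimethylamine to close ring C; no stereocentre is formed.

Step 3
Reactants: 4 7,8-bis(benzyloxy)-4H-chromen-4-one; 5 [4-(benzyloxy)phenyl]boronic acid
Product: 6 (2S)-7,8-bis(benzyloxy)-2-[4-(benzyloxy)phenyl]chroman-4-one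
Conditions: Pd(OCOCF3)2 (5 mol %), (R)-t-BuPyOx (6 mol %), NH4PF6 (30 mol %), H2O (5 equiv), ClCH2CH2Cl, 60 °C
Reagents that add atoms: none
Why: Asymmetric conjugate addition of an arylboronic acid to a chromone with a cationic divalent palladium/pyridine-oxazoline catalyst (Stoltz-type), in which the ligand directs aryl transfer to one face of C2 and so creates the 2S centre (aryl α), the only catalyst-controlled stereocentre of the route.

Step 4
Reactants: 6 (2S)-7,8-bis(benzyloxy)-2-[4-(benzyloxy)phenyl]chroman-4-one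
Product: 7 (2S,4S)-7,8-bis(benzyloxy)-2-[4-(benzyloxy)phenyl]chroman-4-ol
Conditions: NaBH4, MeOH/THF, 0 °C
Reagents that add atoms: none
Why: Borohydride 1,2-reduction of the aryl ketone with axial hydride delivery gives mainly the 2,4-cis alcohol, and the C4 configuration is irrelevant because this centre is removed in step 5.

Step 5
Reactants: 7 (2S,4S)-7,8-bis(benzyloxy)-2-[4-(benzyloxy)phenyl]chroman-4-ol
Product: 9 (2S)-7,8-bis(benzyloxy)-2-[4-(benzyloxy)phenyl]-2H-chromene, via sulfamate ester 8 (not isolated)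
Conditions: Burgess reagent (1.5 equiv), THF, 25 to 50 °C
Reagents that add atoms: none
Why: Burgess dehydration (syn elimination of the sulfamate ester) forms the C3=C4 styrene-type double bond under neutral conditions, which avoids acid-induced opening of the allylic benzylic C2–O bond and so keeps C2 intact.

Step 6
Reactants: 9 (2S)-7,8-bis(benzyloxy)-2-[4-(benzyloxy)phenyl]-2H-chromene
Product: 11 (2R,3R,4R)-7,8-bis(benzyloxy)-2-[4-(benzyloxy)phenyl]-3,4-epoxychromane (epoxide oxygen cis to the 2-aryl group), via bromohydrin 10 (not isolated)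
Conditions: NBS (1.05 equiv), THF/H2O 4:1, 0 °C, dark; then 2 M NaOH (3 equiv), 0 to 20 °C; used crude
Reagents that add atoms: water, O (N-bromosuccinimide, O=C1CCC(=O)N1Br, puts Br into 10 only)
Why: Bromohydrin formation followed by intramolecular Williamson closure, in which the bromonium ion forms on the β-face anti to the 2α-aryl group, water opens it at benzylic C4 from the α-face, and the C4 alkoxide then displaces bromide at C3 with inversion, so the epoxide oxygen ends on the α-face, cis to the aryl group (C3 R, C4 R).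

Step 7
Reactants: 11 (2R,3R,4R)-7,8-bis(benzyloxy)-2-[4-(benzyloxy)phenyl]-3,4-epoxychromane
Product: 12 (2R,3R,4S)-7,8-bis(benzyloxy)-2-[4-(benzyloxy)phenyl]chromane-3,4-diol (2,3-cis-3,4-trans; tri-O-benzyl epioritin-4β-ol)
Conditions: THF/H2O 3:1, AcOH/NaOAc buffer (pH 5), 0 °C, 1 h
Reagents that add atoms: water, O
Why: Mild acid-catalysed hydrolysis of a benzylic epoxide, in which water attacks C4 anti to the departing epoxide oxygen (β-face) while C3 keeps its α-oxygen, giving the 3α,4β-diol.

Step 8
Reactants: 12 (2R,3R,4S)-7,8-bis(benzyloxy)-2-[4-(benzyloxy)phenyl]chromane-3,4-diol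
Product: 13 (2R,3R,4S)-7,8-bis(benzyloxy)-2-[4-(benzyloxy)phenyl]-6-bromochromane-3,4-diol
Conditions: NBS (1.0 equiv), DMF, 0 °C, dark
Reagents that add atoms: N-bromosuccinimide, O=C1CCC(=O)N1Br
Why: Electrophilic aromatic bromination at C6, which is para to the pyran oxygen and ortho to the 7-benzyloxy group and therefore the most nucleophilic ring carbon of the 1,2,3-trioxygenated ring A; the stereocentres are untouched.

Step 9
Reactants: 11 (2R,3R,4R)-7,8-bis(benzyloxy)-2-[4-(benzyloxy)phenyl]-3,4-epoxychromane; 13 (2R,3R,4S)-7,8-bis(benzyloxy)-2-[4-(benzyloxy)phenyl]-6-bromochromane-3,4-diol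
Product: 14 hexa-O-benzyl epioritin-(4β→6)-epioritin-4β-ol (4',7,8-tri-O-benzyl on each unit)
Conditions: NiCl2(MeOCH2CH2OMe) (10 mol %), 2,2'-bipyridine (10 mol %), (C5H5)2TiCl2 (20 mol %), Mn powder (2 equiv), Et3N·HCl (1.5 equiv), DMPU, 25 °C; 11 (1.3 equiv) added in portions
Reagents that add atoms: none
Why: Nickel/titanium co-catalysed reductive cross-electrophile coupling of an epoxide with an aryl bromide (Weix-type, with Nugent–RajanBabu radical epoxide opening), in which trivalent titanium opens the benzylic C4–O bond of 11 to a β-titanoxy C4 radical that is captured by the arylnickel formed from 13, so that C4 reacts as a nucleophilic alkylnickel (β-oxido carbanion equivalent) with the electrophilic C6–Br carbon, and the new bond forms on the β-face, anti to both the 3α-titanoxy group and the 2α-aryl group, giving the 2,3-cis-3,4-trans (4β→6) linkage with C3 carried over unchanged from the epoxide.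

Step 10
Reactants: 14 hexa-O-benzyl epioritin-(4β→6)-epioritin-4β-ol
Product: 15 epioritin-(4β→6)-epioritin-4β-ol, (2R,3R,4S)-2-(4-hydroxyphenyl)-4-[(2R,3R,4S)-3,4,7,8-tetrahydroxy-2-(4-hydroxyphenyl)chroman-6-yl]chromane-3,7,8-triol
Conditions: H2 (1 atm), Pd(OH)2/C (20 wt %), EtOAc/MeOH 1:1, 20 °C, stopped at 6 equiv H2; Sephadex LH-20
Reagents that add atoms: none
Why: Catalytic hydrogenolysis of the six aryl benzyl ethers, which are cleaved much faster than the benzylic C–O bonds of the heterocycles in a neutral medium; no stereocentre is affected.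

**Compound list**
1 | 1-(2,3,4-trihydroxyphenyl)ethan-1-one (gallacetophenone) | CC(=O)c1ccc(O)c(O)c1O | starting material
2 | 1-[3,4-bis(benzyloxy)-2-hydroxyphenyl]ethan-1-one | CC(=O)c1ccc(OCc2ccccc2)c(OCc2ccccc2)c1O | intermediate
3 | (E)-1-[3,4-bis(benzyloxy)-2-hydroxyphenyl]-3-(dimethylamino)prop-2-en-1-one | CN(C)/C=C/C(=O)c1ccc(OCc2ccccc2)c(OCc2ccccc2)c1O | intermediate
4 | 7,8-bis(benzyloxy)-4H-chromen-4-one | O=c1ccoc2c(OCc3ccccc3)c(OCc3ccccc3)ccc12 | intermediate
5 | [4-(benzyloxy)phenyl]boronic acid | OB(O)c1ccc(OCc2ccccc2)cc1 | starting material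
6 | (2S)-7,8-bis(benzyloxy)-2-[4-(benzyloxy)phenyl]chroman-4-one | O=C1C[C@@H](c2ccc(OCc3ccccc3)cc2)Oc2c(OCc3ccccc3)c(OCc3ccccc3)ccc12 | intermediate
7 | (2S,4S)-7,8-bis(benzyloxy)-2-[4-(benzyloxy)phenyl]chroman-4-ol (2,4-cis) | O[C@H]1C[C@@H](c2ccc(OCc3ccccc3)cc2)Oc2c(OCc3ccccc3)c(OCc3ccccc3)ccc12 | intermediate
8 | Burgess sulfamate ester of 7 (4-O-SO2-N(−)-CO2Me, triethylammonium salt) | COC(=O)[N-]S(=O)(=O)O[C@H]1C[C@@H](c2ccc(OCc3ccccc3)cc2)Oc2c(OCc3ccccc3)c(OCc3ccccc3)ccc12.CC[NH+](CC)CC | intermediate
9 | (2S)-7,8-bis(benzyloxy)-2-[4-(benzyloxy)phenyl]-2H-chromene (flav-3-ene, aryl α) | C1=C[C@@H](c2ccc(OCc3ccccc3)cc2)Oc2c(OCc3ccccc3)c(OCc3ccccc3)ccc12 | intermediate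
10 | (2R,3S,4R)-7,8-bis(benzyloxy)-2-[4-(benzyloxy)phenyl]-3-bromochroman-4-ol (2α-aryl, 3β-Br, 4α-OH) | O[C@H]1[C@H](Br)[C@@H](c2ccc(OCc3ccccc3)cc2)Oc2c(OCc3ccccc3)c(OCc3ccccc3)ccc12 | intermediate
11 | (2R,3R,4R)-7,8-bis(benzyloxy)-2-[4-(benzyloxy)phenyl]-3,4-epoxychromane (oxygen cis to 2-aryl) | [C@H]1(c2ccc(OCc3ccccc3)cc2)Oc2c(OCc3ccccc3)c(OCc3ccccc3)ccc2[C@H]2O[C@@H]12 | intermediate
12 | (2R,3R,4S)-7,8-bis(benzyloxy)-2-[4-(benzyloxy)phenyl]chromane-3,4-diol | c1cc2c(c(OCc3ccccc3)c1OCc3ccccc3)O[C@H](c1ccc(OCc3ccccc3)cc1)[C@H](O)[C@H]2O | intermediate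
13 | (2R,3R,4S)-7,8-bis(benzyloxy)-2-[4-(benzyloxy)phenyl]-6-bromochromane-3,4-diol | Brc1cc2c(c(OCc3ccccc3)c1OCc3ccccc3)O[C@H](c1ccc(OCc3ccccc3)cc1)[C@H](O)[C@H]2O | intermediate
14 | hexa-O-benzyl epioritin-(4β→6)-epioritin-4β-ol (upper unit 2α-aryl, 3α-OH, 4β-aryl; lower unit 2α-aryl, 3α-OH, 4β-OH) | c1ccccc1COc1ccc([C@H]2Oc3c(ccc(OCc4ccccc4)c3OCc3ccccc3)[C@H](c3cc4c(c(OCc5ccccc5)c3OCc3ccccc3)O[C@H](c3ccc(OCc5ccccc5)cc3)[C@H](O)[C@H]4O)[C@H]2O)cc1 | intermediate
15 | epioritin-(4β→6)-epioritin-4β-ol (CNP0391561.3) | Oc1ccc([C@H]2Oc3c(ccc(O)c3O)[C@H](c3cc4c(c(O)c3O)O[C@H](c3ccc(O)cc3)[C@H](O)[C@H]4O)[C@H]2O)cc1 | target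

**Step count and risks**
Total steps: 10. Longest linear sequence: 10 steps (steps 1 to 10; epoxide 11 is used twice, once directly in step 9 and once through 12 and 13).

The three steps most likely to fail:

Step 9, the nickel/titanium coupling. The reaction type is known for cyclic and aryl-substituted epoxides, but not for a flavene oxide or for so hindered and electron-rich an aryl bromide. Likely failures are deoxygenation of 11 back to flavene 9, C4–C4 radical dimerisation, and reduction of 13 to 12. The fallback makes the bond in the polar sense. It sets out from epoxide 11 and diol 12 (3 equiv, not brominated) in (CF3)2CHOH/CH2Cl2 at −20 °C, or with 5 mol % Sc(OSO2CF3)3. C6 of 12 opens the benzylic C4–O bond anti to the epoxide oxygen, giving the same stereochemistry. It comes back to the route at 14; step 8 is then not needed and no compound outside the list is made (entry F0).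

Step 6, the cis-epoxide. The face of bromonium formation is only substrate-biased, flavene 9 is air- and acid-sensitive, and 11 is a very labile benzylic epoxide.

Step 10, the debenzylation. The 4-OH of the lower unit is a benzylic alcohol on an electron-rich ring and can be hydrogenolysed once the phenols are free. The fallback sets out from 14. Et3SiOSO2CF3 and 2,6-lutidine in CH2Cl2 at −78 °C cap the three secondary alcohols to give tris(triethylsilyl) ether F1. Hydrogenolysis with H2 and Pd(OH)2/C in EtOAc gives hexaphenol tris(triethylsilyl) ether F2. HF·pyridine buffered with pyridine in THF at 0 °C removes the silyl groups, and the fallback comes back to the route at 15.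

**Further compounds**
F0 | step 9 | none | none
F1 | step 10 | tris-O-(triethylsilyl) ether of 14 (upper 3-O, lower 3-O and 4-O) | c1ccccc1COc1ccc([C@H]2Oc3c(ccc(OCc4ccccc4)c3OCc3ccccc3)[C@H](c3cc4c(c(OCc5ccccc5)c3OCc3ccccc3)O[C@H](c3ccc(OCc5ccccc5)cc3)[C@H](O[Si](CC)(CC)CC)[C@H]4O[Si](CC)(CC)CC)[C@H]2O[Si](CC)(CC)CC)cc1
F2 | step 10 | tris-O-(triethylsilyl) ether of 15 (upper 3-O, lower 3-O and 4-O; all phenols free) | Oc1ccc([C@H]2Oc3c(ccc(O)c3O)[C@H](c3cc4c(c(O)c3O)O[C@H](c3ccc(O)cc3)[C@H](O[Si](CC)(CC)CC)[C@H]4O[Si](CC)(CC)CC)[C@H]2O[Si](CC)(CC)CC)cc1
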